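The target, once made, stands at a fork: it stays free, or a molecule of starting material holds it as idle adduct, and free target can go on with partner to over-reaction product. What counts here is the free form at the end.

| flask | starting material | partner | initiator | remark | time |
|---|---|---|---|---|---|
| teal | 7.3 mM | 10.4 mM | 0.65 mM | run made earlier |  |
| blue | 31 mM | 10.4 mM | 0.65 mM | run made earlier |  |
| eta | 6.0 mM | 10.4 mM | 0.65 mM |  | 25 min |
| alpha | 12 mM | 10.4 mM | 0.65 mM |  | 25 min |
| zeta | 25 mM | 10.4 mM | 0.65 mM |  | 25 min |

* [target] (only what is free in solution) at the end for eta, alpha, zeta, in this order
* the shape of the row from first to last (falls all the way / hardly changes / rises, then falls / falls, then rises / rises all the way)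

- percent here means starting material units held: one ended chains B or idle adduct counts as two
- what is said of target includes idle adduct
- the numbers in the tables scatter by 0.3 percentage points (one standard deviation)
- reactions considered so far: initiator -> 2 initiating radical; starting material + initiating radical -> capped initiator + first chain carrier; partner + first chain carrier <-> target + second chain carrier; starting material + second chain carrier -> released group + first chain carrier; 2 second chain carrier -> ended chains A; 2 first chain carrier -> ended chains B; starting material + target <-> idle adduct; partner + target -> over-reaction product
- in an amount of target, one idle adduct counts as one target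
- the concentration of target that is asked is that of its free form alone
- "hardly changes" means that all values lie within two and a half points (for a concentration: within two and a half percent of the largest)

| run | time / min | target / % | starting material / % |
|---|---|---|---|
| teal | 2.00 | 52.9 | 11.9 |
| teal | 5.00 | 58.2 | 5.9 |
| teal | 10.0 | 56.8 | 4.3 |
| teal | 25.0 | 45.5 | 2.8 |
| blue | 6.00 | 32.8 | 34.7 |
| blue | 12.0 | 33.3 | 32.5 |
| blue | 20.0 | 33.6 | 32.4 |
| blue | 25.0 | 34.0 | 31.9 |

(standard deviation of a reading: 0.3 percentage points)

In the first instants, initiator gives initiating radicals, and starting material turns these into first chain carrier. Partner then changes first carrier into target and second chain carrier, and second carrier takes starting material back to first carrier. In teal, starting material is down to 11.9 % and target up to 52.9 % by 2.00 min. In the middle, blue's target reading barely moves, from 32.8 % to 34.0 %; that is 10.5 mM, level with the partner charge of 10.4 mM, so partner is the limiting reagent in blue. Late on, teal's target falls from 58.2 % to 45.5 %, and over-reaction product is the exit the scheme offers.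

Blue's last readings also give the fork. Starting material stands at 9.89 mM. The units missing from both readings are the adduct's second units plus what ended chains B took. Allowing the initiator charge for those chains, which is a guess, leaves adduct D = 9.92 mM and free target T = 0.619 mM. So the tying constant K = D/(T[S]), with [S] the free starting material, reads 1.62 /mM, a rough reading because T is a small difference. The free share of target is then 1/(1 + K[S]).

Carrying teal's percentages to eta gives a share of 0.786 and 2.15 mM free; to alpha, 0.647 and 3.53 mM. In zeta, with partner limiting, [S] comes to 4.17 mM, which gives 1.34 mM. The forecast says 2.1 mM, 4.8 mM and 1.2 mM, shape rises, then falls, and of zeta that “excess starting material holds most target as adduct”; it stands higher than this reckoning at alpha.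

The flasks give 2.17 mM, 3.30 mM and 1.15 mM, shape rises, then falls.

    initiator → 2 initiating radical (k = 0.00110 /s)
    starting material + initiating radical → capped initiator + first chain carrier (k = 4.60 × 10⁵ /M/s)
    partner + first chain carrier ⇌ target + second chain carrier (K = 0.570, k = 3.30 × 10⁵ /M/s)
    starting material + second chain carrier → released group + first chain carrier (k = 82000 /M/s)
    2 second chain carrier → ended chains A (k = 9.00 × 10⁶ /M/s)
    2 first chain carrier → ended chains B (k = 3.00 × 10⁸ /M/s)
    starting material + target ⇌ idle adduct, settled at all times (K = 1800 /M)
    partner + target → over-reaction product (k = 0.130 /M/s)

With the simulated target and starting material, and K kept at the rough reading of 1.62 /mM, the free share gives 3.46 mM for alpha and 1.26 mM for zeta, more than the flasks' 3.30 mM and 1.15 mM. In eta, the half-life of free target by over-reaction at the end is 24 min against a run of 25 min, and over-reaction product stands at 35.2 %.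

The earlier runs and the new flask stem from a simulated flask with made-up constants, and the scatter is random.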